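The left-handed product comes from the left-handed substrate, which is half of the racemate, so its yield is half the fraction of that substrate consumed. We ask how far each flask can go and how fast it gets there.

the same everywhere: left-handed substrate 0.25 M; partner 0.500 M; free catalyst 0.50 mM; impurity 0.11 mM; right-handed substrate 0.25 M; time 20 h
- alpha: temperature 45 °C
- delta: temperature 20 °C
- beta: at 20 °C until 15 h, from then on at 45 °C

    2 partner → self-condensation product (k1 = 1.65 × 10⁻⁶ M⁻¹ s⁻¹, Ea1 = 87.0 kJ mol⁻¹)
    partner + free catalyst + left-handed substrate → free catalyst + left-handed product (k2 = 0.171 M⁻² s⁻¹, Ea2 = 44.0 kJ mol⁻¹)
    free catalyst + impurity → spent catalyst (k3 = 3.57 M⁻¹ s⁻¹, Ea3 = 56.0 kJ mol⁻¹)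
    partner → decomposed reagent (k4 = 7.10 × 10⁻⁷ s⁻¹, Ea4 = 114 kJ mol⁻¹)
    partner + free catalyst + right-handed substrate → free catalyst + right-handed product (k5 = 0.0794 M⁻² s⁻¹, Ea5 = 44.0 kJ mol⁻¹)
    (constants at 20 °C)

- free catalyst is single-handed; left-handed substrate and right-handed substrate are mirror images of each other, charged as a racemate, each of them at the stated concentration
- a doubled species enters its step squared and goes two at a time
- all constants are for 20 °C and move with temperature by the activation energies

- which flask leads in amount of left-handed product, in percent of the left-handed substrate and right-handed substrate together charged ("all alike" within 1.5 percentage points) (alpha / delta / beta / all alike)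
- how much left-handed product is there at the end, in percent of the left-handed substrate and right-handed substrate together charged: alpha
- how much left-handed product is there at the end, in percent of the left-handed substrate and right-handed substrate together charged: delta
- how much left-handed product is there at the end, in percent of the left-handed substrate and right-handed substrate together charged: beta

First the catalyst. The impurity is smaller than the catalyst charge and meets it on a time of 9.34 min, much shorter than the run. So we count 0.390 mM of free catalyst at work from the start.

Next the clock, for delta. There c(partner) equals the two substrates together. The waste of partner by decomposition and self-condensation is 0.00850 h⁻¹ at the charge. The catalytic constant of partner, a pseudo-first-order constant at the charge, is 0.0879 h⁻¹, about ten times that waste. So partner and substrate pool fall nearly together, as a second-order decay. The pool's rest is one over one plus x, where x is the mean of the rate constants of the two product-forming steps times c(free catalyst), the charged c(partner) and time. In delta x is 1.76. The left-handed substrate goes faster than the pool, and we take its rest as the pool's rest raised to n, twice its constant over the sum of both, or 1.37. The ratio of the constants is the selectivity factor, and heat leaves it alone. Delta then gives 37.5%.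

Alpha is hot, so we need a budget. The catalytic constant becomes 0.363 h⁻¹ and the waste 0.199 h⁻¹. At the charge the productive share, the catalytic constant of partner over that constant plus its waste, is 64.6%. Partner's first half-life in alpha is 1.23 h, shorter than the run, so we let the share set the conversion. The pool's rest raised to n gives 37.9% for alpha, level with delta.

Beta runs the clock cold to 15 h, which leaves a pool fraction of 0.431, with partner counted equal. At that pool the hot constants are 0.157 h⁻¹ and 0.143 h⁻¹, a share of 52.2%. If that partner were used up, beta would reach 44.3%. This is the weak link. The hot stage lasts 5.00 h, and at this rate a fraction of 0.777 of the partner goes, less than the whole. Reforged, beta stands at 42.2%, ahead of the other two by more than the margin.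

The forecast names beta, with 37%, 36.8% and 40.7% for alpha, delta and beta, its beta below ours, on the ground that “beta spends most of the partner cleanly cold and then finishes it hot”.

The simulation gives 37.2% in alpha, 36.8% in delta and 40.6% in beta, so beta leads. In alpha 0.47% of the partner charge remains at the end, with 60.5% of the substrates converted. The neighbour of alpha with 2.0 × 10⁻⁴ M of free catalyst keeps the same impurity, which leaves 0.0900 mM. Its catalytic constant shrinks in proportion, and the productive share drops to 29.6%. Through n that gives 19.1%. That neighbour holds 20.6% of left-handed product.

The numbers of this flask were chosen freely; the rest is arithmetic.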